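Read this flask off the violet run, not the red: it carries the same nucleophile and free base, but twice the electrophile.

| flask | electrophile | nucleophile | free base | remark | time |
|---|---|---|---|---|---|
| red | 0.80 M | 0.80 M | 0.80 M | run made earlier |  |
| violet | 0.40 M | 1.6 M | 0.80 M | run made earlier |  |
| flask | 0.80 M | 1.60 M | 0.800 M |  | 20 h |

| run | time / h | electrophile / % | target / % |
|---|---|---|---|
| red | 2.50 | 96 | 2 |
| red | 5.00 | 94 | 1 |
| red | 8.00 | 88 | 9 |
| red | 10.0 | 90 | 10 |
| red | 12.0 | 85 | 11 |
| violet | 1.00 | 94 | 0 |
| violet | 3.00 | 91 | 11 |
| violet | 6.00 | 84 | 14 |
| violet | 8.00 | 76 | 16 |
| violet | 12.0 | 71 | 22 |

(standard deviation of a reading: 2 percentage points)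

- part of the electrophile that has reacted at 20 h
- share of the unused nucleophile that is free and not bound as protonated nucleophile, at 20 h

- a species is counted by the electrophile in it: one side product counts as two
- what was read earlier has a scatter of 2 percentage points, one standard deviation
- what may be going on: electrophile + nucleophile <-> acid set free + target; acid set free + free base <-> salt of the base; free base + target -> over-reaction product; nucleophile + acid set free <-> protonated nucleophile; electrophile + target -> side product
- the earlier runs do not show how much of nucleophile is bound; that part of a forecast is a guess

Follow one electrophile molecule. Violet still holds 71% of its charge at 12.0 h, which gives 0.0285 h⁻¹. Call this the hourly chance of being taken, the pseudo-first-order constant: the logarithm of charge over remainder, per hour. Red, with half the nucleophile but also twice the electrophile, reads 0.0135 h⁻¹, about half of violet. Two settings differ there, so tie the chance to the nucleophile charge as an assumption, taken from the step electrophile + nucleophile, not as a finding. Both runs hold the same free base, so comparing them says nothing on it; assume it plays no part in the chance.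

Carry the chance over unchanged: this flask should keep 56.5% at 20 h, so 43.5% reacted. This flask charges more electrophile per nucleophile than violet, so expect its nucleophile to sink further and the chance with it. Against that, violet's last electrophile and target readings sum to less than the charge, which hints at a second fork, electrophile + target to side product. Assume the two cancel.

The forecast says 41% reacted and 94% free, “with no visible slowing”. This reckoning gives more reacted and offers nothing on the free share.

The flask gives 45.3% reacted and 99.1% free.

    electrophile + nucleophile ⇌ acid set free + target (K = 0.118, k = 0.0189 L mol⁻¹ h⁻¹)
    acid set free + free base ⇌ salt of the base, settled at all times (K = 1050 L mol⁻¹)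
    free base + target → over-reaction product (k = 0.0546 L mol⁻¹ h⁻¹)
    nucleophile + acid set free ⇌ protonated nucleophile, settled at all times (K = 13.0 L mol⁻¹)
    electrophile + target → side product (k = 0.0260 L mol⁻¹ h⁻¹)

Now take the neighbour, with free base cut to 0.32 M, or 0.400 equiv on the electrophile. Its nucleophile charge and time stand as in the flask, so the hourly chance 0.0285 h⁻¹ again leaves 56.5% and predicts 43.5% reacted. The neighbour gives 45.4%. Its over-reaction product is 2.51% against 9.91% in the flask, and the free share of its unused nucleophile stands at 94.7%.

(The runs were computed with constants of no real substance.)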